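**Retrosynthetic overview**
1. Target 23 ⇐ MOM removal from 22 ⇐ aromatic Claisen rearrangement of the 2'-O-(1,1-dimethylallyl) ether 20 (C3' is the only free ortho position) ⇐ phenol 18 ⇐ (R)-isoflavan 17.
2. The C3 stereocentre ⇐ Ir-catalysed asymmetric hydrogenation of the C3=C4 bond of isoflav-3-ene 16.
3. The pyran ring (O1–C2–C3–C4–C4a–C8a) ⇐ one-carbon ring expansion of the furan ring of benzofuran 7: the aryl-bearing carbon of chlorodiazirine 12, which carries the whole B ring, is inserted into the furan C2=C3 bond (cyclopropanation, electrocyclic opening to the isoflavylium ion, hydride at C2).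
4. Enabling feature: C3, the only carbon of the pyran ring that bears the B ring, lies between O–CH2 (C2) and the benzylic CH2 (C4). This is exactly where a carbon inserted into the enol-ether C2=C3 bond of a benzofuran ends up, and the ring oxygen O1 drives the opening of the chlorocyclopropane to the aromatic benzopyrylium.
5. Ring order: A and B rings are bought (1 and 8); furan ring by Sonogashira coupling/5-endo cyclisation (step 2); pyran ring by ring expansion (step 7).

Key step: step 7

Remark on the chemistry: the stereocentre (C3 of the chroman) is (R) in the target as drawn. The sense of induction of the hydrogenation catalyst is not predicted here, so the ligand antipode that gives (3R)-17 is to be chosen in a test run. Compounds 1, 3, 8 and 19 are taken as commercial.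

**Step 1**
Reactants: 1 2,6-dihydroxy-4-methoxybenzaldehyde
Product: 2 2,6-dihydroxy-3-iodo-4-methoxybenzaldehyde
Conditions: NIS (1.0 equiv), MeCN, 0 °C
Reagents that add atoms: N-iodosuccinimide, O=C1CCC(=O)N1I
Why: Electrophilic aromatic iodination of the phloroglucinol-type ring should be fast, and because C3 and C5 are equivalent by symmetry one equivalent of reagent should give a single mono-iodide.

**Step 2**
Reactants: 2 2,6-dihydroxy-3-iodo-4-methoxybenzaldehyde; 3 ethynyltrimethylsilane
Product: 6 6-hydroxy-4-methoxy-1-benzofuran-7-carbaldehyde, via silylalkyne 4 (not isolated), via terminal alkyne 5 (not isolated)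
Conditions: Pd(PPh3)2Cl2 (3 mol %), CuI (5 mol %), Et3N, DMF, rt → 40 °C; then TBAF, 60 °C
Reagents that add atoms: none
Why: Sonogashira coupling followed by fluoride desilylation and Cu/base-mediated 5-endo-dig cycloisomerisation of the o-ethynylphenol (Castro–Stephens-type benzofuran synthesis) should close the furan ring, and only the hydroxyl ortho to the alkyne can cyclise, which fixes the 7-formyl-6-hydroxy-4-methoxy pattern.

**Step 3**
Reactants: 6 6-hydroxy-4-methoxy-1-benzofuran-7-carbaldehyde
Product: 7 4-methoxy-6-(methoxymethoxy)-1-benzofuran-7-carbaldehyde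
Conditions: MOMCl, i-Pr2NEt, CH2Cl2, 0 °C → rt
Reagents that add atoms: chloromethyl methyl ether, COCCl
Why: O-alkylation of the phenol (Williamson-type acetal formation) should mask the O–H bond that would otherwise be inserted by the carbene of step 7, while the ether keeps the ring electron-rich.

**Step 4**
Reactants: 8 2-hydroxy-4-methoxybenzonitrile
Product: 9 4-methoxy-2-[(triisopropylsilyl)oxy]benzonitrile
Conditions: TIPSCl, imidazole, DMF, rt
Reagents that add atoms: chlorotriisopropylsilane, CC(C)[Si](Cl)(C(C)C)C(C)C
Why: Silylation of the phenol should give a bulky ether that tolerates amide base and hypochlorite, offers no C–H bond on the carbon next to oxygen for carbene insertion, and is later removable by fluoride orthogonally to the MOM group.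

**Step 5**
Reactants: 9 4-methoxy-2-[(triisopropylsilyl)oxy]benzonitrile
Product: 11 4-methoxy-2-[(triisopropylsilyl)oxy]benzamidinium chloride, via lithium amidinate 10 (not isolated)
Conditions: LiHMDS, THF, 0 °C → rt; then HCl in EtOH, 0 °C
Reagents that add atoms: lithium bis(trimethylsilyl)amide, [Li+].C[Si](C)(C)[N-][Si](C)(C)C; hydrogen chloride, Cl
Why: Addition of the silylamide to the nitrile followed by N-desilylation with ethanolic HCl is the standard amidine synthesis from aryl nitriles, and the cold, brief acid treatment should leave the aryl TIPS ether intact.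

**Step 6**
Reactants: 11 4-methoxy-2-[(triisopropylsilyl)oxy]benzamidinium chloride
Product: 12 3-chloro-3-{4-methoxy-2-[(triisopropylsilyl)oxy]phenyl}-3H-diazirine
Conditions: aq NaOCl, LiCl, DMSO/pentane, 0 °C → rt; product kept cold and dark and used at once
Reagents that add atoms: sodium hypochlorite, [Na+].[O-]Cl
Why: Graham oxidation (N-chlorination, cyclisation and chloride exchange) is the established route from benzamidinium salts to aryl chlorodiazirines, including p-anisyl examples, and the basic hypochlorite medium should not chlorinate the ring or cleave the TIPS ether.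

**Step 7**
Reactants: 7 4-methoxy-6-(methoxymethoxy)-1-benzofuran-7-carbaldehyde; 12 3-chloro-3-{4-methoxy-2-[(triisopropylsilyl)oxy]phenyl}-3H-diazirine
Product: 16 5-methoxy-7-(methoxymethoxy)-3-{4-methoxy-2-[(triisopropylsilyl)oxy]phenyl}-2H-chromene-8-carbaldehyde, via arylchlorocarbene 13 (not isolated), via chlorocyclopropane 14 (not isolated), via isoflavylium chloride 15 (not isolated)
Conditions: 12 (1.5 equiv, added over 2 h), MeCN, 50 °C, dark; then Et3SiH (2 equiv), 0 °C → rt
Reagents that add atoms: none
Why: Proposed new method: thermal loss of N2 from 12 should release singlet arylchlorocarbene 13, which adds [2+1] to the C2=C3 enol-ether bond of 7 to give chlorocyclopropane 14; ionisation of the C–Cl bond, pushed by the furan oxygen lone pair and the electron-rich aryl group, then triggers disrotatory 2π-electrocyclic cleavage of the shared C2–C3 bond, so that the carbene carbon sits between them in the aromatic isoflavylium ion 15. The closest known reaction types are the Ciamician–Dennstedt carbon-atom insertion of arylchlorocarbenes from chlorodiazirines into indoles, pyrroles and indenes, and the dihalocarbene ring expansion of benzofurans to 3-halo-2H-chromenes. The pyran ring is therefore not closed by a cyclisation but arises from the five-membered furan ring by one-carbon ring expansion, and the inserted carbon brings the whole B ring, which can only end at C3 between the O–CH2 carbon and the benzylic carbon. No stereocentre survives the step, because the cyclopropane stereocentres are erased on aromatisation and C3 is set in step 8. The step needs chemoselectivity of the carbene for the furan double bond over the aldehyde oxygen and the benzene rings, which the absence of any other alkene, the reversibility of carbonyl-ylide formation and the irreversibility of cyclopropanation should secure. It also needs hydride delivery to C2 rather than C4, which is expected because C2 is the unhindered oxocarbenium carbon whereas C4 is shielded by the 5-methoxy group and deactivated by the 5,7-dioxygenation; Et3SiH is added only after the diazirine is consumed, since the carbene would insert into Si–H.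

**Step 8**
Reactants: 16 5-methoxy-7-(methoxymethoxy)-3-{4-methoxy-2-[(triisopropylsilyl)oxy]phenyl}-2H-chromene-8-carbaldehyde
Product: 17 (3R)-5-methoxy-7-(methoxymethoxy)-3-{4-methoxy-2-[(triisopropylsilyl)oxy]phenyl}chromane-8-carbaldehyde
Conditions: [Ir(cod)(L*)]BArF (2 mol %, L* = chiral P,N ligand of the PHOX type, antipode chosen to give 3R), H2 (50 bar), CH2Cl2, rt
Reagents that add atoms: none
Why: Ir-catalysed asymmetric hydrogenation of trisubstituted cyclic styrenes is a known route from 3-aryl-2H-chromenes to isoflavans; the chiral P,N ligand differentiates the enantiotopic faces of C3=C4 and so sets C3 under catalyst control, and no other alkene is present while aldehyde and arenes should not be reduced.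

**Step 9**
Reactants: 17 (3R)-5-methoxy-7-(methoxymethoxy)-3-{4-methoxy-2-[(triisopropylsilyl)oxy]phenyl}chromane-8-carbaldehyde
Product: 18 (3R)-3-(2-hydroxy-4-methoxyphenyl)-5-methoxy-7-(methoxymethoxy)chromane-8-carbaldehyde
Conditions: TBAF, AcOH, THF, 0 °C
Reagents that add atoms: none
Why: Fluoride-induced cleavage of the aryl silyl ether under acetic acid buffering should free only the 2'-hydroxyl, leaving the MOM ether, the aldehyde and the non-acidic C3 stereocentre untouched.

**Step 10**
Reactants: 18 (3R)-3-(2-hydroxy-4-methoxyphenyl)-5-methoxy-7-(methoxymethoxy)chromane-8-carbaldehyde; 19 tert-butyl 2-methylbut-3-en-2-yl carbonate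
Product: 20 (3R)-5-methoxy-7-(methoxymethoxy)-3-{4-methoxy-2-[(2-methylbut-3-en-2-yl)oxy]phenyl}chromane-8-carbaldehyde
Conditions: Pd(PPh3)4 (5 mol %), THF, 0 °C
Reagents that add atoms: none
Why: Decarboxylative Tsuji–Trost O-allylation of phenols with 1,1-dimethylallyl carbonates is known to deliver the tertiary (reverse-prenyl) aryl ether under kinetic control at low temperature, and the only free hydroxyl is the 2'-OH.

**Step 11**
Reactants: 20 (3R)-5-methoxy-7-(methoxymethoxy)-3-{4-methoxy-2-[(2-methylbut-3-en-2-yl)oxy]phenyl}chromane-8-carbaldehyde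
Product: 22 (3R)-3-[2-hydroxy-4-methoxy-3-(3-methylbut-2-en-1-yl)phenyl]-5-methoxy-7-(methoxymethoxy)chromane-8-carbaldehyde, via ortho-dienone 21 (not isolated)
Conditions: PhMe, 110 °C (sealed tube)
Reagents that add atoms: none
Why: The aromatic Claisen rearrangement ([3,3]) of the 1,1-dimethylallyl aryl ether should transfer the allyl unit with inversion to C3', the only unsubstituted ortho position, giving the linear prenyl group after tautomerisation of the dienone, with the remote C3 stereocentre unaffected.

**Step 12**
Reactants: 22 (3R)-3-[2-hydroxy-4-methoxy-3-(3-methylbut-2-en-1-yl)phenyl]-5-methoxy-7-(methoxymethoxy)chromane-8-carbaldehyde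
Product: 23 (3R)-7-hydroxy-3-[2-hydroxy-4-methoxy-3-(3-methylbut-2-en-1-yl)phenyl]-5-methoxychromane-8-carbaldehyde
Conditions: HCl (0.5 M in MeOH, catalytic), 0 °C → rt
Reagents that add atoms: none
Why: Acid-catalysed acetal exchange (methanolysis) of the MOM ether is assisted by the ortho-formyl group and should therefore proceed under conditions mild enough to spare the o-prenylphenol from cyclisation to a dimethylchroman.

**Compound list**
1 | 2,6-dihydroxy-4-methoxybenzaldehyde | COc1cc(O)c(C=O)c(O)c1 | starting material
2 | 2,6-dihydroxy-3-iodo-4-methoxybenzaldehyde | COc1cc(O)c(C=O)c(O)c1I | intermediate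
3 | ethynyltrimethylsilane | C#C[Si](C)(C)C | starting material
4 | 2,6-dihydroxy-4-methoxy-3-[(trimethylsilyl)ethynyl]benzaldehyde | COc1cc(O)c(C=O)c(O)c1C#C[Si](C)(C)C | intermediate (not isolated)
5 | 3-ethynyl-2,6-dihydroxy-4-methoxybenzaldehyde | COc1cc(O)c(C=O)c(O)c1C#C | intermediate (not isolated)
6 | 6-hydroxy-4-methoxy-1-benzofuran-7-carbaldehyde | COc1cc(O)c(C=O)c2occc12 | intermediate
7 | 4-methoxy-6-(methoxymethoxy)-1-benzofuran-7-carbaldehyde | COCOc1cc(OC)c2ccoc2c1C=O | intermediate
8 | 2-hydroxy-4-methoxybenzonitrile | COc1ccc(C#N)c(O)c1 | starting material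
9 | 4-methoxy-2-[(triisopropylsilyl)oxy]benzonitrile | COc1ccc(C#N)c(O[Si](C(C)C)(C(C)C)C(C)C)c1 | intermediate
10 | lithium N,N'-bis(trimethylsilyl)-4-methoxy-2-[(triisopropylsilyl)oxy]benzamidinate | [Li+].COc1ccc(C(=N[Si](C)(C)C)[N-][Si](C)(C)C)c(O[Si](C(C)C)(C(C)C)C(C)C)c1 | intermediate (not isolated)
11 | 4-methoxy-2-[(triisopropylsilyl)oxy]benzamidinium chloride | COc1ccc(C(N)=[NH2+])c(O[Si](C(C)C)(C(C)C)C(C)C)c1.[Cl-] | intermediate
12 | 3-chloro-3-{4-methoxy-2-[(triisopropylsilyl)oxy]phenyl}-3H-diazirine | COc1ccc(C2(Cl)N=N2)c(O[Si](C(C)C)(C(C)C)C(C)C)c1 | intermediate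
13 | chloro{4-methoxy-2-[(triisopropylsilyl)oxy]phenyl}carbene | COc1ccc([C]Cl)c(O[Si](C(C)C)(C(C)C)C(C)C)c1 | intermediate (not isolated)
14 | 1-chloro-6-methoxy-4-(methoxymethoxy)-1-{4-methoxy-2-[(triisopropylsilyl)oxy]phenyl}-1a,6b-dihydro-1H-cyclopropa[b][1]benzofuran-3-carbaldehyde (cis-fused, racemic, Cl/aryl configuration undefined) | COCOc1cc(OC)c2c(c1C=O)OC1C2C1(Cl)c1ccc(OC)cc1O[Si](C(C)C)(C(C)C)C(C)C | intermediate (not isolated)
15 | 8-formyl-5-methoxy-7-(methoxymethoxy)-3-{4-methoxy-2-[(triisopropylsilyl)oxy]phenyl}chromenylium chloride | COCOc1cc(OC)c2cc(-c3ccc(OC)cc3O[Si](C(C)C)(C(C)C)C(C)C)c[o+]c2c1C=O.[Cl-] | intermediate (not isolated)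
16 | 5-methoxy-7-(methoxymethoxy)-3-{4-methoxy-2-[(triisopropylsilyl)oxy]phenyl}-2H-chromene-8-carbaldehyde | COCOc1cc(OC)c2c(c1C=O)OCC(=C2)c1ccc(OC)cc1O[Si](C(C)C)(C(C)C)C(C)C | intermediate
17 | (3R)-5-methoxy-7-(methoxymethoxy)-3-{4-methoxy-2-[(triisopropylsilyl)oxy]phenyl}chromane-8-carbaldehyde | COc1ccc([C@@H]2COc3c(C=O)c(OCOC)cc(OC)c3C2)c(O[Si](C(C)C)(C(C)C)C(C)C)c1 | intermediate
18 | (3R)-3-(2-hydroxy-4-methoxyphenyl)-5-methoxy-7-(methoxymethoxy)chromane-8-carbaldehyde | COc1ccc([C@@H]2COc3c(C=O)c(OCOC)cc(OC)c3C2)c(O)c1 | intermediate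
19 | tert-butyl 2-methylbut-3-en-2-yl carbonate | CC(C)(C)OC(=O)OC(C)(C)C=C | starting material
20 | (3R)-5-methoxy-7-(methoxymethoxy)-3-{4-methoxy-2-[(2-methylbut-3-en-2-yl)oxy]phenyl}chromane-8-carbaldehyde | COc1ccc([C@@H]2COc3c(C=O)c(OCOC)cc(OC)c3C2)c(OC(C)(C)C=C)c1 | intermediate
21 | (3R)-5-methoxy-3-[4-methoxy-5-(3-methylbut-2-en-1-yl)-6-oxocyclohexa-1,3-dien-1-yl]-7-(methoxymethoxy)chromane-8-carbaldehyde (ring sp3 centre undefined) | COC1=CC=C([C@@H]2COc3c(C=O)c(OCOC)cc(OC)c3C2)C(=O)C1CC=C(C)C | intermediate (not isolated)
22 | (3R)-3-[2-hydroxy-4-methoxy-3-(3-methylbut-2-en-1-yl)phenyl]-5-methoxy-7-(methoxymethoxy)chromane-8-carbaldehyde | COc1ccc([C@@H]2COc3c(C=O)c(OCOC)cc(OC)c3C2)c(O)c1CC=C(C)C | intermediate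
23 | (3R)-7-hydroxy-3-[2-hydroxy-4-methoxy-3-(3-methylbut-2-en-1-yl)phenyl]-5-methoxychromane-8-carbaldehyde | COc1ccc([C@@H]2COc3c(C=O)c(O)cc(OC)c3C2)c(O)c1CC=C(C)C | target

**Step count and risks**
Total step count: 12. Longest linear sequence: 9 steps (steps 1–3 then 7–12; the B-ring branch, steps 4–6 then 7–12, is equally long).

Steps most likely to fail:

1. Step 7 (proposed new method). The carbene may be captured by the aldehyde oxygen, or the electron-rich diazirine may decompose before cyclopropanation; the chlorocyclopropane may ionise incompletely; hydride may be delivered to C4 instead of C2. Fallback, setting out from 7 and returning at 16: the same ring expansion is done with a dihalocarbene, a known reaction class for benzofurans, and the B ring is attached afterwards. Benzofuran 7 is heated with phenyl(tribromomethyl)mercury (neutral dibromocarbene source, benzene, 80 °C), which should give the dibromocyclopropane F1 and, by loss of bromide and electrocyclic opening, the 3-bromochromenylium bromide F2; Et3SiH then reduces this at C2 to the 3-bromo-2H-chromene F3. In parallel, commercial 2-bromo-5-methoxyphenol is silylated (TIPSCl, imidazole, DMF) to the aryl bromide F4 and borylated (B2pin2, Pd(dppf)Cl2, KOAc, dioxane, 90 °C) to the pinacol boronate F5. Suzuki–Miyaura coupling of F3 with F5 (Pd(dppf)Cl2, K3PO4, dioxane/H2O, 70 °C) should give 16. This detour needs no diazirine and so also covers a failure of steps 4–6.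

2. Step 8. Facial discrimination may be poor or turnover may stall because of the bulky ortho-silyloxy aryl group, and acidic Ir–H species may cause loss of the MOM group. Fallback, setting out from 16 and returning at 17: hydrogenation with an achiral catalyst (Crabtree catalyst, H2, CH2Cl2) to the racemic isoflavan F6, followed by separation of the enantiomers by preparative chiral SFC; the (R)-enantiomer is 17 and the (S)-enantiomer F7 is discarded.

3. Step 10. The phenoxide may attack the primary terminus of the π-allyl complex, giving the linear O-prenyl ether (which would rearrange to the wrong C-substituent), or C-allylation may compete. Fallback, setting out from 18 and returning at 20: Cu-catalysed propargylation with 3-chloro-3-methylbut-1-yne (CuCl2·2H2O cat., DBU, MeCN, 0 °C), which can only give the tertiary propargyl ether F8, followed by Lindlar semi-hydrogenation (H2, Pd/CaCO3/Pb, quinoline, EtOAc) to 20.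

**Further compounds**
F1 | step 7 | 1,1-dibromo-6-methoxy-4-(methoxymethoxy)-1a,6b-dihydro-1H-cyclopropa[b][1]benzofuran-3-carbaldehyde | COCOc1cc(OC)c2c(c1C=O)OC1C2C1(Br)Br
F2 | step 7 | 3-bromo-8-formyl-5-methoxy-7-(methoxymethoxy)chromenylium bromide | COCOc1cc(OC)c2cc(Br)c[o+]c2c1C=O.[Br-]
F3 | step 7 | 3-bromo-5-methoxy-7-(methoxymethoxy)-2H-chromene-8-carbaldehyde | COCOc1cc(OC)c2c(c1C=O)OCC(Br)=C2
F4 | step 7 | (2-bromo-5-methoxyphenoxy)triisopropylsilane | COc1ccc(Br)c(O[Si](C(C)C)(C(C)C)C(C)C)c1
F5 | step 7 | 2-{4-methoxy-2-[(triisopropylsilyl)oxy]phenyl}-4,4,5,5-tetramethyl-1,3,2-dioxaborolane | COc1ccc(B2OC(C)(C)C(C)(C)O2)c(O[Si](C(C)C)(C(C)C)C(C)C)c1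
F6 | step 8 | racemic 5-methoxy-7-(methoxymethoxy)-3-{4-methoxy-2-[(triisopropylsilyl)oxy]phenyl}chromane-8-carbaldehyde | COc1ccc(C2COc3c(C=O)c(OCOC)cc(OC)c3C2)c(O[Si](C(C)C)(C(C)C)C(C)C)c1
F7 | step 8 | (3S)-5-methoxy-7-(methoxymethoxy)-3-{4-methoxy-2-[(triisopropylsilyl)oxy]phenyl}chromane-8-carbaldehyde | COc1ccc([C@H]2COc3c(C=O)c(OCOC)cc(OC)c3C2)c(O[Si](C(C)C)(C(C)C)C(C)C)c1
F8 | step 10 | (3R)-5-methoxy-7-(methoxymethoxy)-3-{4-methoxy-2-[(2-methylbut-3-yn-2-yl)oxy]phenyl}chromane-8-carbaldehyde | COc1ccc([C@@H]2COc3c(C=O)c(OCOC)cc(OC)c3C2)c(OC(C)(C)C#C)c1
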